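**Remarks on the chemistry**

- Ring positions follow flavone numbering (O1, C2, C3, C4, C4a, C5 to C8, C8a; ring B primed).
- Ketene 5 is not a stock chemical. It is taken as generated on demand by pyrolysis of acetone and fed as a gas; this counts as reagent preparation, not as a step.

## Analysis of the target

Artelasticin is a flavone: a 4H-chromen-4-one in which the benzo ring A (C4a to C8a) is fused to the pyranone ring C (O1, C2, C3, C4), with a 2,4-dihydroxyphenyl ring B on C2. The molecule has no stereocentre. It carries three 3-methylbut-2-enyl (prenyl) groups on C3, C6 and C8 and four phenolic hydroxyls on C5, C7, C2' and C4'.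

The sensitive groups are the three trisubstituted alkenes, two of which sit next to phenols. Acid closes 2,2-dimethylchroman rings from the C5 or C7 hydroxyl onto the C6 or C8 prenyl group, hydrogen halides add to the alkenes, and hydrogenolysis or strong Lewis acids are excluded. Every protecting group therefore has to leave under neutral or basic conditions.

The hard part is ring A: a fully substituted phloroglucinol with two C-prenyl groups. Direct prenylation of phloroglucinol derivatives gives O-alkyl, geminal dialkyl and over-alkylated products. In addition, the C3 prenyl group has to be placed next to the C2 aryl group.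

The strategy rests on the strict alternation around ring A: oxygen on C8a, prenyl on C8, oxygen on C7, prenyl on C6, oxygen on C5, carbon (C4) on C4a. The pairs C7/C8 and C5/C6 each have the substitution pattern of a prenyl ynol ether, and C8a/C4a that of a ketene. Ring A can thus be assembled from two molecules of one siloxyalkyne and one molecule of ketene, with each prenyl group fixed on its carbon before the ring exists.

## Retrosynthetic reasoning

**20 from 19.** No skeletal bond is cut. All four phenols of 20 are masked in 19 as silyl ethers, so that the last step needs only fluoride and no acid touches the prenyl groups.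

**19 from 12 and 18.** Ring C is opened at C4–C3 and O1–C2. This is the most convergent cut: salicylaldehyde 12 holds all of ring A and C4, and alkyne 18 holds ring B, C2, C3 and the C3 prenyl group. The forward reaction has to activate the aldehyde C–H bond of 12, insert 18 with the prenyl-bearing carbon toward the acyl carbon, and close the C–O bond from the free ortho hydroxyl.

**18 from 15 and 16, 15 from 14, 14 from 13.** The sp–sp3 bond between the alkyne and the prenyl CH2 is cut, giving acetylide 17 (made in the flask from dibromoalkene 15) and prenyl bromide 16. The alkyne carbon is traced back to the formyl group of 14, and 14 to commercial 13 by silylation. The forward sequence must avoid protic base, which would strip the aryl silyl ethers.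

**12 from 11.** The C4a–C4 bond is cut. Phenol 11 has a single unsubstituted ring carbon, ortho to its free hydroxyl, so formylation has only one site. Once C4 is attached, the two oxygen-bearing carbons flanking it differ only in their protecting state, so loss of the silyl group on the C5 oxygen would do no harm.

**11 from 6 and 4 (key disconnection).** Ring A is cut at C8a–C8, C7–C6 and C8a–C4a. Cyclobutenone 6 supplies C8a with its oxygen, C4a, C5 with its oxygen and C6 with its prenyl group. Siloxyalkyne 4 supplies C7 with its oxygen and C8 with its prenyl group. This cut is chosen over any prenylation of an existing phloroglucinol because both prenyl groups arrive already bonded to defined carbons, and the oxygen that must become O1 is the only one set free. The forward reaction has to open 6, join the resulting ketene to 4 in the right orientation, and close the six-membered ring.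

An alkyl ether on the C3 oxygen of the cyclobutenone would be the more conventional choice. It would, however, leave an aryl alkyl ether on C5 that could later be cleaved only with chelating Lewis acids, which the prenyl groups do not tolerate. A silyl ether is used instead.

**6 from 4 and 5.** The four-membered ring is cut into siloxyalkyne 4 and ketene 5 ([2+2]). The same alkyne 4 therefore serves twice, and no second ynol ether has to be made.

**4 from 2, 2 from 1.** Siloxyalkyne 4 comes from ester 2 by one-carbon homologation through ynolate 3 and O-silylation. Ester 2 comes from commercial acid 1.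

## Alternatives that were turned down

**Alternative 1:** Ring C is made the route-defining cut (C4–C3 and O1–C2). A ring A salicylaldehyde, 2-hydroxy-4,6-bis(methoxymethoxy)-3,5-diprenylbenzaldehyde A2, and the aryl prenyl alkyne A3 are joined by cyclopentadienyl rhodium catalysis with a divalent copper oxidant to give artelasticin tetrakis(methoxymethyl) ether A1.

- For: the union is fully convergent, brings the C2 aryl and C3 prenyl groups in one operation, and its regiochemistry follows from the insertion step.
- Against: all difficulty moves into A2. Direct double C-prenylation of a 2,4,6-trioxygenated benzaldehyde competes with O-alkylation and geminal dialkylation. An iterative ortho-lithiation route to A2 is long and linear. The four acetal groups of A1 must be removed with acid from a product with three prenyl groups beside hydroxyls.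
- Comparison: on ring C this alternative is exactly as strong as the chosen plan, which uses the same type of union in step 9. It is stronger on step count if A2 can be had quickly. The chosen strategy offers instead a ring A in which each prenyl group is placed by construction, and an all-silyl protection that leaves with fluoride.

**Alternative 2:** Ring C is cut at C4–C4a and O1–C2. 2,4-Diprenylphloroglucinol A5 and the α-prenyl aroylacetate A6 are heated together without solvent at well above 200 °C to give artelasticin 2',4'-bis(tert-butyldimethylsilyl) ether A4 directly.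

- For: it is the shortest plan. The free ring carbon of A5 is flanked by two equivalent hydroxyls, so only one chromone can form, and the C5 and C7 hydroxyls need no protection.
- Against: free phenols ortho to prenyl groups cyclise to chromans or rearrange at this temperature. An α-substituted β-keto ester is a sluggish partner for acylating a hexasubstituted ring. The coumarin mode of condensation competes. Aryl silyl ethers exchange with free phenols in the melt. A5 still has to be made by selective double C-prenylation.
- Comparison: it is stronger on step economy. It is weaker on every point of functional-group tolerance and leaves the ring A problem unsolved. The hottest step of the chosen route is 135 °C in neutral solution.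

**Alternative 3:** Ring B is cut at C5'–C6' and C1'–C2'. The 2-ethynylchromone A8 reacts with the bis(silyloxy)methoxydiene A9 in a cycloaddition; loss of the methoxy and silyl groups aromatises ring B to give artelasticin 5,7-bis(methoxymethyl) ether A7.

- For: the polarised diene sets the 2',4'-dioxygenation pattern regioselectively, and ring B could be varied late.
- Against: ring B is the easiest part of the molecule and is available intact in 13. A8 already contains everything difficult (diprenylated ring A, the C3 prenyl group) plus an alkyne on C2, so the sequence is long and linear. The alkyne is activated only vinylogously through C2=C3 and is flanked by the C3 prenyl group, so heating is needed, under which the diene degrades or adds in conjugate fashion at C2. The acetals again require acid.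
- Comparison: its only advantage is flexibility in ring B, which this target does not need. The chosen strategy spends its key step on ring A, where the structural problem lies.

Key step: step 4

## Route

Step 1
Reactants: 1 4-methylpent-3-enoic acid
Product: 2 ethyl 4-methylpent-3-enoate
Conditions: EtI, K2CO3, DMF, rt
Reagents that add atoms: iodoethane CCI
Why: SN2 O-alkylation of the carboxylate; basic conditions are chosen because acid-catalysed esterification would risk lactonisation of the β,γ-unsaturated acid through the tertiary cation and migration of the double bond.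

Step 2
Reactants: 2 ethyl 4-methylpent-3-enoate
Product: 4 triisopropyl[(5-methylhex-4-en-1-yn-1-yl)oxy]silane, via lithium 5-methylhex-4-en-1-yn-1-olate 3 (not isolated)
Conditions: CH2Br2, lithium 2,2,6,6-tetramethylpiperidide, THF, −78 °C; LiN(SiMe3)2; n-BuLi, −78 °C → rt; then i-Pr3SiCl (excess), −78 °C → rt
Reagents that add atoms: dibromomethane BrCBr; chlorotriisopropylsilane CC(C)[Si](Cl)(C(C)C)C(C)C
Why: Kowalski ester homologation: the dibromomethyl anion adds to the ester, and bromine–lithium exchange with 1,2-shift of the alkyl group gives ynolate 3 (the new alkyne carbon comes from CH2Br2); the bulky silyl chloride silylates 3 on oxygen rather than carbon. Low temperature and the hindered amide base keep the acidic allylic α-protons of 2 from being removed before addition.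

Step 3
Reactants: 4 triisopropyl[(5-methylhex-4-en-1-yn-1-yl)oxy]silane; 5 ketene (ethenone)
Product: 6 2-(3-methylbut-2-en-1-yl)-3-[(triisopropylsilyl)oxy]cyclobut-2-en-1-one
Conditions: CH2=C=O (excess, gas stream), CH2Cl2, −20 → 0 °C
Reagents that add atoms: none
Why: [2+2] cycloaddition of a ketene with an electron-rich ynol silyl ether, a known entry to 3-siloxycyclobutenones: the carbon β to oxygen of 4 attacks the carbonyl carbon of 5 and the ring closes at the oxygen-bearing carbon, so the prenyl group ends up on C2 and the siloxy group on C3. The parent ketene does not add to unactivated trisubstituted alkenes at this temperature; 6 is a vinylogous silyl ester and is isolated without aqueous acid or base.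

Step 4
Reactants: 6 2-(3-methylbut-2-en-1-yl)-3-[(triisopropylsilyl)oxy]cyclobut-2-en-1-one; 4 triisopropyl[(5-methylhex-4-en-1-yn-1-yl)oxy]silane
Product: 11 2,4-bis(3-methylbut-2-en-1-yl)-3,5-bis[(triisopropylsilyl)oxy]phenol, via siloxyvinylketene 7 (not isolated), via vinylcyclobutenone 8 (not isolated), via dienylketene 9 (not isolated), via cyclohexadienone 10 (not isolated)
Conditions: 4 (1.3 equiv), toluene (degassed), 100 °C, then 135 °C, sealed tube
Reagents that add atoms: none
Why: Danheiser benzannulation with a siloxyalkyne as ketenophile: heating opens 6 by four-electron electrocyclic cleavage of its C1–C4 bond to vinylketene 7. The ketene C=C of 7 adds to 4 in a [2+2] cycloaddition in which the nucleophilic, prenyl-bearing alkyne carbon bonds to the ketene carbonyl carbon (future C8a–C8) and the oxygen-bearing alkyne carbon to the ketene α-carbon (future C7–C6), giving 8. Further heating opens 8 by a second four-electron electrocyclic reaction to dienylketene 9, and ring A closes by a thermal disrotatory six-electron electrocyclisation between the ketene carbon and the terminal CH2 (C8a–C4a) to give 10, which tautomerises to the aromatic phenol 11. The closest known reaction type is the benzannulation of alkyl- or aryl-substituted cyclobutenones with triisopropylsiloxyalkynes to resorcinol monosilyl ethers; a cyclobutenone with oxygen on C3 is a less common partner and is expected to open more slowly because of its vinylogous ester character, hence the two temperature stages. The selectivity the step needs is the orientation of the [2+2] addition, and it is secured by the polarisation of the ynol ether (the carbon β to oxygen is the nucleophile) matched with the electrophilic central carbon of the ketene. Opening of 8 can turn either the siloxyvinyl or the prenyl group toward the ketene and only the (3E) isomer 9 can cyclise, but the opening is reversible, so the other isomer should return through 8. No stereocentre is formed in 11; the quaternary carbon of 8 is racemic and becomes an sp2 ring carbon. A small excess of 4 keeps 7 from acylating the phenol as it forms, and the unactivated prenyl double bonds, held one carbon from the ketene, should not take part in [2+2] reactions.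

Step 5
Reactants: 11 2,4-bis(3-methylbut-2-en-1-yl)-3,5-bis[(triisopropylsilyl)oxy]phenol
Product: 12 2-hydroxy-3,5-bis(3-methylbut-2-en-1-yl)-4,6-bis[(triisopropylsilyl)oxy]benzaldehyde
Conditions: MgCl2, Et3N, (CH2O)n, THF, reflux
Reagents that add atoms: paraformaldehyde (as formaldehyde) C=O
Why: Magnesium-mediated ortho-formylation of a phenol (Casnati–Skattebøl conditions): the magnesium phenoxide delivers formaldehyde to the ortho carbon through a six-membered chelate and a second equivalent of formaldehyde oxidises the benzylic alkoxide by hydride transfer. Only one ring carbon of 11 is unsubstituted and it is ortho to the free hydroxyl; nothing in the medium is acidic enough to affect the prenyl groups or the aryl silyl ethers.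

Step 6
Reactants: 13 2,4-dihydroxybenzaldehyde
Product: 14 2,4-bis[(tert-butyldimethylsilyl)oxy]benzaldehyde
Conditions: t-BuMe2SiCl, imidazole, DMF, rt
Reagents that add atoms: tert-butylchlorodimethylsilane CC(C)(C)[Si](C)(C)Cl
Why: Standard silylation of both phenols; silyl rather than acetal protection is chosen so that ring B is unmasked by fluoride in the last step.

Step 7
Reactants: 14 2,4-bis[(tert-butyldimethylsilyl)oxy]benzaldehyde
Product: 15 {[4-(2,2-dibromoethenyl)-1,3-phenylene]bis(oxy)}bis[tert-butyl(dimethyl)silane]
Conditions: CBr4, PPh3, Zn, CH2Cl2, rt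
Reagents that add atoms: tetrabromomethane BrC(Br)(Br)Br
Why: First stage of the Corey–Fuchs sequence, a Wittig-type olefination by the dibromomethylene phosphorane formed in the flask; zinc as halogen scavenger avoids Ph3PBr2 and HBr, which would cleave the aryl silyl ethers.

Step 8
Reactants: 15 {[4-(2,2-dibromoethenyl)-1,3-phenylene]bis(oxy)}bis[tert-butyl(dimethyl)silane]; 16 prenyl bromide (1-bromo-3-methylbut-2-ene)
Product: 18 {[4-(5-methylhex-4-en-1-yn-1-yl)-1,3-phenylene]bis(oxy)}bis[tert-butyl(dimethyl)silane], via lithium arylethynide 17 (not isolated)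
Conditions: n-BuLi (2.1 equiv), THF, −78 → 0 °C; then CuI (10 mol%), 16, 0 °C → rt
Reagents that add atoms: none
Why: Second stage of the Corey–Fuchs sequence (bromine–lithium exchange, loss of LiBr with 1,2-shift, deprotonation) gives acetylide 17, which is allylated in the same flask; copper catalysis makes the coupling with the primary allylic bromide fast and directs it to the unsubstituted terminus (SN2), the quaternary SN2' centre being disfavoured. The aprotic one-pot procedure avoids carbonate in methanol, under which aryl silyl ethers are lost.

Step 9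
Reactants: 12 2-hydroxy-3,5-bis(3-methylbut-2-en-1-yl)-4,6-bis[(triisopropylsilyl)oxy]benzaldehyde; 18 {[4-(5-methylhex-4-en-1-yn-1-yl)-1,3-phenylene]bis(oxy)}bis[tert-butyl(dimethyl)silane]
Product: 19 2-{2,4-bis[(tert-butyldimethylsilyl)oxy]phenyl}-3,6,8-tris(3-methylbut-2-en-1-yl)-5,7-bis[(triisopropylsilyl)oxy]-4H-chromen-4-one
Conditions: [Cp*RhCl2]2 (5 mol%), Cu(OAc)2 (2.2 equiv), o-xylene, 120 °C, Ar
Reagents that add atoms: none
Why: Oxidative annulation of a salicylaldehyde with an internal aryl alkyl alkyne, a known route to 2-aryl-3-alkylchromones: the phenoxide directs cleavage of the aldehyde C–H bond, the alkyne inserts with its aryl-bearing carbon next to rhodium so that the acyl carbon bonds to the prenyl-bearing carbon (C4–C3), and C–O reductive elimination closes O1–C2. Cu(OAc)2 returns monovalent rhodium to the trivalent state; the acetate-buffered medium should leave silyl ethers and trisubstituted alkenes intact, and loss of the silyl group on the C5 oxygen would be harmless because of the symmetry of ring A.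

Step 10
Reactants: 19 2-{2,4-bis[(tert-butyldimethylsilyl)oxy]phenyl}-3,6,8-tris(3-methylbut-2-en-1-yl)-5,7-bis[(triisopropylsilyl)oxy]-4H-chromen-4-one
Product: 20 artelasticin, 2-(2,4-dihydroxyphenyl)-5,7-dihydroxy-3,6,8-tris(3-methylbut-2-en-1-yl)-4H-chromen-4-one
Conditions: Bu4NF, AcOH, THF, 0 °C → rt
Reagents that add atoms: none
Why: Fluoride-induced cleavage of all four aryl silyl ethers (strong Si–F bond, phenoxide leaving groups), buffered with acetic acid so that the tetraphenol is not kept as a polyanion; no Brønsted or Lewis acid able to cyclise a prenyl group onto a neighbouring hydroxyl is present.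

## Compound list

1 | 4-methylpent-3-enoic acid | CC(C)=CCC(=O)O | starting material
2 | ethyl 4-methylpent-3-enoate | CCOC(=O)CC=C(C)C | intermediate
3 | lithium 5-methylhex-4-en-1-yn-1-olate | [Li+].[O-]C#CCC=C(C)C | intermediate (not isolated)
4 | triisopropyl[(5-methylhex-4-en-1-yn-1-yl)oxy]silane | CC(C)=CCC#CO[Si](C(C)C)(C(C)C)C(C)C | intermediate
5 | ketene (ethenone), generated on demand from acetone | C=C=O | starting material
6 | 2-(3-methylbut-2-en-1-yl)-3-[(triisopropylsilyl)oxy]cyclobut-2-en-1-one | O=C1CC(O[Si](C(C)C)(C(C)C)C(C)C)=C1CC=C(C)C | intermediate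
7 | 2-(3-methylbut-2-en-1-yl)-3-[(triisopropylsilyl)oxy]buta-1,3-dien-1-one | O=C=C(CC=C(C)C)C(=C)O[Si](C(C)C)(C(C)C)C(C)C | intermediate (not isolated)
8 | 2,4-bis(3-methylbut-2-en-1-yl)-3-[(triisopropylsilyl)oxy]-4-{1-[(triisopropylsilyl)oxy]ethenyl}cyclobut-2-en-1-one (racemic) | O=C1C(CC=C(C)C)=C(O[Si](C(C)C)(C(C)C)C(C)C)C1(CC=C(C)C)C(=C)O[Si](C(C)C)(C(C)C)C(C)C | intermediate (not isolated)
9 | (3E)-2,4-bis(3-methylbut-2-en-1-yl)-3,5-bis[(triisopropylsilyl)oxy]hexa-1,3,5-trien-1-one | O=C=C(CC=C(C)C)/C(O[Si](C(C)C)(C(C)C)C(C)C)=C(/CC=C(C)C)C(=C)O[Si](C(C)C)(C(C)C)C(C)C | intermediate (not isolated)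
10 | 2,4-bis(3-methylbut-2-en-1-yl)-3,5-bis[(triisopropylsilyl)oxy]cyclohexa-2,4-dien-1-one | O=C1CC(O[Si](C(C)C)(C(C)C)C(C)C)=C(CC=C(C)C)C(O[Si](C(C)C)(C(C)C)C(C)C)=C1CC=C(C)C | intermediate (not isolated)
11 | 2,4-bis(3-methylbut-2-en-1-yl)-3,5-bis[(triisopropylsilyl)oxy]phenol | Oc1cc(O[Si](C(C)C)(C(C)C)C(C)C)c(CC=C(C)C)c(O[Si](C(C)C)(C(C)C)C(C)C)c1CC=C(C)C | intermediate
12 | 2-hydroxy-3,5-bis(3-methylbut-2-en-1-yl)-4,6-bis[(triisopropylsilyl)oxy]benzaldehyde | O=Cc1c(O)c(CC=C(C)C)c(O[Si](C(C)C)(C(C)C)C(C)C)c(CC=C(C)C)c1O[Si](C(C)C)(C(C)C)C(C)C | intermediate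
13 | 2,4-dihydroxybenzaldehyde | O=Cc1ccc(O)cc1O | starting material
14 | 2,4-bis[(tert-butyldimethylsilyl)oxy]benzaldehyde | O=Cc1ccc(O[Si](C)(C)C(C)(C)C)cc1O[Si](C)(C)C(C)(C)C | intermediate
15 | {[4-(2,2-dibromoethenyl)-1,3-phenylene]bis(oxy)}bis[tert-butyl(dimethyl)silane] | BrC(Br)=Cc1ccc(O[Si](C)(C)C(C)(C)C)cc1O[Si](C)(C)C(C)(C)C | intermediate
16 | prenyl bromide (1-bromo-3-methylbut-2-ene) | CC(C)=CCBr | starting material
17 | lithium {2,4-bis[(tert-butyldimethylsilyl)oxy]phenyl}ethynide | [Li]C#Cc1ccc(O[Si](C)(C)C(C)(C)C)cc1O[Si](C)(C)C(C)(C)C | intermediate (not isolated)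
18 | {[4-(5-methylhex-4-en-1-yn-1-yl)-1,3-phenylene]bis(oxy)}bis[tert-butyl(dimethyl)silane] | CC(C)=CCC#Cc1ccc(O[Si](C)(C)C(C)(C)C)cc1O[Si](C)(C)C(C)(C)C | intermediate
19 | 2-{2,4-bis[(tert-butyldimethylsilyl)oxy]phenyl}-3,6,8-tris(3-methylbut-2-en-1-yl)-5,7-bis[(triisopropylsilyl)oxy]-4H-chromen-4-one | CC(C)=CCc1c(O[Si](C(C)C)(C(C)C)C(C)C)c(CC=C(C)C)c2oc(-c3ccc(O[Si](C)(C)C(C)(C)C)cc3O[Si](C)(C)C(C)(C)C)c(CC=C(C)C)c(=O)c2c1O[Si](C(C)C)(C(C)C)C(C)C | intermediate
20 | artelasticin, 2-(2,4-dihydroxyphenyl)-5,7-dihydroxy-3,6,8-tris(3-methylbut-2-en-1-yl)-4H-chromen-4-one | CC(C)=CCc1c(O)c(CC=C(C)C)c2oc(-c3ccc(O)cc3O)c(CC=C(C)C)c(=O)c2c1O | target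

## Step count and least certain steps

Total: 10 steps. Longest linear sequence: 7 steps (steps 1, 2, 3, 4, 5, 9 and 10, from acid 1 to 20). The ring B branch (steps 6 to 8) joins at step 9.

**Step 4 (key step).** The most likely failure is a first ring opening of 6 that is too slow because of its vinylogous ester stabilisation. At the temperature then needed, siloxyalkyne 4 can be lost by silyl shift and oligomerisation, or ketene 7 can be consumed by dimerisation or by acylating the phenol as it forms. The sequence may also stall at the stage of 8 if the second stage is not hot enough. Opening 6 by irradiation at room temperature before heating is the first adjustment.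

The fallback changes the approach and builds ring A by iterative directed ortho-lithiation. It sets out from prenyl bromide 16 and purchased phloroglucinol F1 and comes back to the route at 12, replacing steps 2 to 5:

- F1 is converted with chloromethyl methyl ether and i-Pr2NEt into 1,3,5-tris(methoxymethoxy)benzene F2.
- Lithiation of F2 with n-BuLi between two acetal groups and alkylation with 16 should give 1,3,5-tris(methoxymethoxy)-2-(3-methylbut-2-en-1-yl)benzene F3.
- A second lithiation and alkylation with 16 should give 1,3,5-tris(methoxymethoxy)-2,4-bis(3-methylbut-2-en-1-yl)benzene F4.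
- A third lithiation at the last free position with DMF quench should give 2,4,6-tris(methoxymethoxy)-3,5-bis(3-methylbut-2-en-1-yl)benzaldehyde F5.
- Catalytic HCl in methanol at room temperature should release 2,4,6-trihydroxy-3,5-bis(3-methylbut-2-en-1-yl)benzaldehyde F6.
- Two equivalents of i-Pr3SiOTf with 2,6-lutidine should silylate the para hydroxyl and one of the two equivalent ortho hydroxyls, leaving the hydrogen-bonded one free, which is 12.

The price is the loss of the convergent ring A construction and one mildly acidic step at an early, inexpensive stage.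

**Step 9.** The likely failures are slow alkyne insertion, because 18 carries a bulky ortho silyloxy group and 12 is fully substituted, and isomerisation of the doubly activated propargylic–allylic CH2 of 18 to allenic or conjugated isomers under hot acetate. Decarbonylation after C–H cleavage is a further risk.

The fallback builds ring C stepwise. It sets out from 12 and from acetylide 17 (made from 15 as in step 8) and comes back at 19:

- Addition of 17 (2.2 equiv, the first equivalent deprotonating the phenol) to 12 should give racemic 3-{2,4-bis[(tert-butyldimethylsilyl)oxy]phenyl}-1-{2-hydroxy-3,5-bis(3-methylbut-2-en-1-yl)-4,6-bis[(triisopropylsilyl)oxy]phenyl}prop-2-yn-1-ol F7.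
- MnO2 oxidation should give the corresponding ynone, 3-{2,4-bis[(tert-butyldimethylsilyl)oxy]phenyl}-1-{2-hydroxy-3,5-bis(3-methylbut-2-en-1-yl)-4,6-bis[(triisopropylsilyl)oxy]phenyl}prop-2-yn-1-one F8.
- 6-endo oxa-Michael closure catalysed by 4-(dimethylamino)pyridine in DMF should give the 3-unsubstituted flavone 2-{2,4-bis[(tert-butyldimethylsilyl)oxy]phenyl}-6,8-bis(3-methylbut-2-en-1-yl)-5,7-bis[(triisopropylsilyl)oxy]-4H-chromen-4-one F9.
- Lithiation of F9 at C3 with LDA at −78 °C and alkylation with 16 should give 19.

**Step 5.** The likely failure is slow attack of formaldehyde at a carbon squeezed between the hydroxyl and a bulky silyloxy group. The intermediate quinone methide could then be trapped by a second molecule of 11 (diarylmethane formation), or the oxidation could stop at the salicyl alcohol.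

The fallback replaces the chelation-controlled process by electrophilic substitution. It sets out from 11 and comes back at 12. Vilsmeier–Haack reaction (POCl3, DMF, 0 °C) at the only free, strongly activated position should give the aryl iminium salt N-{2-hydroxy-3,5-bis(3-methylbut-2-en-1-yl)-4,6-bis[(triisopropylsilyl)oxy]benzylidene}-N-methylmethanaminium chloride F10. Hydrolysis with aqueous NaOAc should give 12.

**Step 3.** The likely failures are loss or dimerisation of gaseous ketene before it adds, and hydrolytic loss of the silyl group from the vinylogous silyl ester 6 during isolation.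

The fallback uses a ketene equivalent generated in solution. It sets out from 4 and comes back at 6. Dichloroketene (from Cl3CCOCl and zinc–copper couple, Et2O), used in no more than one equivalent so that the far more nucleophilic ynol ether reacts before the prenyl alkene, should give 4,4-dichloro-2-(3-methylbut-2-en-1-yl)-3-[(triisopropylsilyl)oxy]cyclobut-2-en-1-one F11. Reductive dechlorination with Zn, AcOH and N,N,N',N'-tetramethylethylenediamine in EtOH at 0 °C should give 6.

## Further compounds

F1 | step 4 | benzene-1,3,5-triol (phloroglucinol, purchased) | Oc1cc(O)cc(O)c1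
F2 | step 4 | 1,3,5-tris(methoxymethoxy)benzene | COCOc1cc(OCOC)cc(OCOC)c1
F3 | step 4 | 1,3,5-tris(methoxymethoxy)-2-(3-methylbut-2-en-1-yl)benzene | COCOc1cc(OCOC)c(CC=C(C)C)c(OCOC)c1
F4 | step 4 | 1,3,5-tris(methoxymethoxy)-2,4-bis(3-methylbut-2-en-1-yl)benzene | COCOc1cc(OCOC)c(CC=C(C)C)c(OCOC)c1CC=C(C)C
F5 | step 4 | 2,4,6-tris(methoxymethoxy)-3,5-bis(3-methylbut-2-en-1-yl)benzaldehyde | COCOc1c(C=O)c(OCOC)c(CC=C(C)C)c(OCOC)c1CC=C(C)C
F6 | step 4 | 2,4,6-trihydroxy-3,5-bis(3-methylbut-2-en-1-yl)benzaldehyde | O=Cc1c(O)c(CC=C(C)C)c(O)c(CC=C(C)C)c1O
F7 | step 9 | 3-{2,4-bis[(tert-butyldimethylsilyl)oxy]phenyl}-1-{2-hydroxy-3,5-bis(3-methylbut-2-en-1-yl)-4,6-bis[(triisopropylsilyl)oxy]phenyl}prop-2-yn-1-ol (racemic) | OC(C#Cc1ccc(O[Si](C)(C)C(C)(C)C)cc1O[Si](C)(C)C(C)(C)C)c1c(O)c(CC=C(C)C)c(O[Si](C(C)C)(C(C)C)C(C)C)c(CC=C(C)C)c1O[Si](C(C)C)(C(C)C)C(C)C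
F8 | step 9 | 3-{2,4-bis[(tert-butyldimethylsilyl)oxy]phenyl}-1-{2-hydroxy-3,5-bis(3-methylbut-2-en-1-yl)-4,6-bis[(triisopropylsilyl)oxy]phenyl}prop-2-yn-1-one | O=C(C#Cc1ccc(O[Si](C)(C)C(C)(C)C)cc1O[Si](C)(C)C(C)(C)C)c1c(O)c(CC=C(C)C)c(O[Si](C(C)C)(C(C)C)C(C)C)c(CC=C(C)C)c1O[Si](C(C)C)(C(C)C)C(C)C
F9 | step 9 | 2-{2,4-bis[(tert-butyldimethylsilyl)oxy]phenyl}-6,8-bis(3-methylbut-2-en-1-yl)-5,7-bis[(triisopropylsilyl)oxy]-4H-chromen-4-one | CC(C)=CCc1c(O[Si](C(C)C)(C(C)C)C(C)C)c(CC=C(C)C)c2oc(-c3ccc(O[Si](C)(C)C(C)(C)C)cc3O[Si](C)(C)C(C)(C)C)cc(=O)c2c1O[Si](C(C)C)(C(C)C)C(C)C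
F10 | step 5 | N-{2-hydroxy-3,5-bis(3-methylbut-2-en-1-yl)-4,6-bis[(triisopropylsilyl)oxy]benzylidene}-N-methylmethanaminium chloride | C[N+](C)=Cc1c(O)c(CC=C(C)C)c(O[Si](C(C)C)(C(C)C)C(C)C)c(CC=C(C)C)c1O[Si](C(C)C)(C(C)C)C(C)C.[Cl-]
F11 | step 3 | 4,4-dichloro-2-(3-methylbut-2-en-1-yl)-3-[(triisopropylsilyl)oxy]cyclobut-2-en-1-one | O=C1C(CC=C(C)C)=C(O[Si](C(C)C)(C(C)C)C(C)C)C1(Cl)Cl
A1 | alternative 1 | artelasticin tetrakis(methoxymethyl) ether | CC(C)=CCc1c(OCOC)c(CC=C(C)C)c2oc(-c3ccc(OCOC)cc3OCOC)c(CC=C(C)C)c(=O)c2c1OCOC
A2 | alternative 1 | 2-hydroxy-4,6-bis(methoxymethoxy)-3,5-bis(3-methylbut-2-en-1-yl)benzaldehyde | O=Cc1c(O)c(CC=C(C)C)c(OCOC)c(CC=C(C)C)c1OCOC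
A3 | alternative 1 | 2,4-bis(methoxymethoxy)-1-(5-methylhex-4-en-1-yn-1-yl)benzene | CC(C)=CCC#Cc1ccc(OCOC)cc1OCOC
A4 | alternative 2 | artelasticin 2',4'-bis(tert-butyldimethylsilyl) ether | CC(C)=CCc1c(O)c(CC=C(C)C)c2oc(-c3ccc(O[Si](C)(C)C(C)(C)C)cc3O[Si](C)(C)C(C)(C)C)c(CC=C(C)C)c(=O)c2c1O
A5 | alternative 2 | 2,4-bis(3-methylbut-2-en-1-yl)benzene-1,3,5-triol | Oc1cc(O)c(CC=C(C)C)c(O)c1CC=C(C)C
A6 | alternative 2 | ethyl 2-{2,4-bis[(tert-butyldimethylsilyl)oxy]benzoyl}-5-methylhex-4-enoate | CCOC(=O)C(CC=C(C)C)C(=O)c1ccc(O[Si](C)(C)C(C)(C)C)cc1O[Si](C)(C)C(C)(C)C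
A7 | alternative 3 | artelasticin 5,7-bis(methoxymethyl) ether | CC(C)=CCc1c(OCOC)c(CC=C(C)C)c2oc(-c3ccc(O)cc3O)c(CC=C(C)C)c(=O)c2c1OCOC
A8 | alternative 3 | 2-ethynyl-5,7-bis(methoxymethoxy)-3,6,8-tris(3-methylbut-2-en-1-yl)-4H-chromen-4-one | C#Cc1oc2c(CC=C(C)C)c(OCOC)c(CC=C(C)C)c(OCOC)c2c(=O)c1CC=C(C)C
A9 | alternative 3 | 1-methoxy-1,3-bis(trimethylsilyloxy)buta-1,3-diene | COC(O[Si](C)(C)C)=CC(=C)O[Si](C)(C)C
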